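**Retrosynthetic overview**

1. Feature: on the ten-membered carbocycle (C1–C10) the C1 acetoxy group and the C10 methyl group are syn along C9–C10–C1–C2 (1S,10S). This is the pattern left by syn addition of H (to C10) and OH (to C1) across a Z C1=C10 alkene, so the target is taken back to 1(10)Z-ene 21.
2. Key disconnection: the C1=C10 bond of 21, by ring-closing metathesis of epoxy butenolide 20 (C1 vinyl at the end of the butenyl chain on C4, C10 isopropenyl on the C8 carbinol).
3. 20 comes from C7-iodo butenolide 14 by formylation at C7 and catalyst-controlled methallylation (C8). 14 comes from propargylic mesylate 12 by Pd-catalysed hydrocarboxylation and iodolactonisation of the allenoic acid (C6 by axis-to-centre transfer).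
4. 12 comes from epoxy aldehyde 6 and a silyl propargyl ether. C4/C5 come from Sharpless epoxidation of an E allylic alcohol made by carbocupration of ethyl but-2-ynoate.
5. Ring order: oxirane (step 3), butenolide (step 10), ten-membered carbocycle (step 15); then hydroboration, acetate, methacrylate, desilylation.

Key step: step 15

Remark: germacrane numbering is used for all intermediates (carbocycle C1–C10, lactone O on C6 and carbonyl C12, hydroxymethyl carbon C13 on C11, C14 on C10, C15 on C4); the target is 1S,4R,5R,6S,8S,10S.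

**Route**

Step 1
Reactants: 1 ethyl but-2-ynoate; 2 but-3-enylmagnesium bromide
Product: 3 ethyl (2E)-3-methylhepta-2,6-dienoate
Conditions: 2, CuBr·SMe2 (1 equiv each), THF, −40 °C; then 1, −78 °C; sat. NH4Cl at −78 °C
Reagents that add atoms: none
Why: Carbocupration (syn conjugate addition of an organocopper reagent to an alkynoate) followed by cold protonation of the alkenylcopper places the butenyl chain trans to the ester, which fixes the E geometry needed for the trans C4–C5 oxirane.

Step 2
Reactants: 3 ethyl (2E)-3-methylhepta-2,6-dienoate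
Product: 4 (2E)-3-methylhepta-2,6-dien-1-ol
Conditions: i-Bu2AlH (2.2 equiv), CH2Cl2, −78 °C; Rochelle salt work-up
Reagents that add atoms: none
Why: DIBAL-H 1,2-reduction of an α,β-unsaturated ester gives the allylic alcohol and leaves both alkenes untouched.

Step 3
Reactants: 4 (2E)-3-methylhepta-2,6-dien-1-ol
Product: 5 [(2R,3R)-3-(but-3-en-1-yl)-3-methyloxiran-2-yl]methanol
Conditions: Ti(OiPr)4 (5 mol%), D-(−)-diethyl tartrate (6 mol%), t-BuOOH, 4 Å MS, CH2Cl2, −20 °C
Reagents that add atoms: tert-butyl hydroperoxide, CC(C)(C)OO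
Why: Sharpless asymmetric epoxidation: the titanium–D-(−)-tartrate complex delivers oxygen only to the allylic alkene and from the face that gives the 2R,3R epoxy alcohol (C4 R and C5 R of the target), the remote vinyl group being inert.

Step 4
Reactants: 5 [(2R,3R)-3-(but-3-en-1-yl)-3-methyloxiran-2-yl]methanol
Product: 6 (2S,3R)-3-(but-3-en-1-yl)-3-methyloxirane-2-carbaldehyde
Conditions: Dess–Martin periodinane, pyridine, CH2Cl2, 0 °C → rt
Reagents that add atoms: none
Why: Dess–Martin oxidation under buffered conditions should give the epoxy aldehyde without opening the oxirane or epimerising its CH carbon (the descriptor changes only through CIP priorities).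

Step 5
Reactants: 6 (2S,3R)-3-(but-3-en-1-yl)-3-methyloxirane-2-carbaldehyde; 7 tert-butyldimethyl(prop-2-yn-1-yloxy)silane
Product: 9 1-[(2R,3R)-3-(but-3-en-1-yl)-3-methyloxiran-2-yl]-4-[tert-butyl(dimethyl)silyl]oxybut-2-yn-1-ol (both C6 epimers), via lithium acetylide 8 (not isolated)
Conditions: 7, n-BuLi, THF, −78 °C; then 6, −78 °C; sat. NH4Cl
Reagents that add atoms: none
Why: Acetylide 1,2-addition to the aldehyde at −78 °C forms the C6–C7 bond; the carbinol epimers (Felkin–Anh addition should favour the 6R one) are not separated because the next two steps reset C6.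

Step 6
Reactants: 9 propargylic alcohol (both C6 epimers)
Product: 10 1-[(2S,3R)-3-(but-3-en-1-yl)-3-methyloxiran-2-yl]-4-[tert-butyl(dimethyl)silyl]oxybut-2-yn-1-one
Conditions: Dess–Martin periodinane, pyridine, CH2Cl2, 0 °C
Reagents that add atoms: none
Why: Dess–Martin oxidation of the propargylic alcohol converges both epimers on a single ynone under non-basic conditions that the α,β-epoxy ketone tolerates.

Step 7
Reactants: 10 epoxy ynone
Product: 11 (1R)-1-[(2R,3R)-3-(but-3-en-1-yl)-3-methyloxiran-2-yl]-4-[tert-butyl(dimethyl)silyl]oxybut-2-yn-1-ol (6R carbinol)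
Conditions: Ru[(S,S)-TsNCHPhCHPhNH](p-cymene) (2 mol%), i-PrOH, rt
Reagents that add atoms: none
Why: Noyori asymmetric transfer hydrogenation of an α,β-acetylenic ketone: the (S,S)-catalyst, which recognises the alkyne as the unsaturated substituent, should deliver hydride to the face that gives the 6R alcohol, the same erythro epimer that the epoxy ketone itself favours, so catalyst and substrate act in the same sense.

Step 8
Reactants: 11 (6R)-propargylic alcohol
Product: 12 (1R)-1-[(2R,3R)-3-(but-3-en-1-yl)-3-methyloxiran-2-yl]-4-[tert-butyl(dimethyl)silyl]oxybut-2-yn-1-yl methanesulfonate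
Conditions: MsCl, Et3N, CH2Cl2, −40 °C; used crude
Reagents that add atoms: methanesulfonyl chloride, CS(=O)(=O)Cl
Why: Mesylation of the secondary propargylic alcohol occurs at oxygen with retention at C6 and at a temperature at which chloride does not displace the sulfonate.

Step 9
Reactants: 12 propargylic mesylate
Product: 13 (aR)-4-[(2R,3R)-3-(but-3-en-1-yl)-3-methyloxiran-2-yl]-2-({[tert-butyl(dimethyl)silyl]oxy}methyl)buta-2,3-dienoic acid
Conditions: Pd(PPh3)4 (5 mol%), CO (1 atm), H2O, 2,6-lutidine, THF, 0 °C → rt; used crude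
Reagents that add atoms: carbon monoxide, [C-]#[O+]; water, O
Why: Palladium-catalysed hydrocarboxylation of a propargylic sulfonate to a 2,3-allenoic acid: zerovalent palladium attacks C11 anti to the leaving group (SN2′), CO inserts into the allenyl–palladium bond with retention and water cleaves the acylpalladium, so the C6 centre is transcribed into the aR axis, while 2,6-lutidine takes up the sulfonic acid to protect the oxirane.

Step 10
Reactants: 13 allenoic acid
Product: 14 (5R)-5-[(2R,3R)-3-(but-3-en-1-yl)-3-methyloxiran-2-yl]-3-({[tert-butyl(dimethyl)silyl]oxy}methyl)-4-iodofuran-2(5H)-one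
Conditions: I2, NaHCO3, MeCN, 0 °C, dark
Reagents that add atoms: iodine, II
Why: Iodolactonisation of a 2,3-allenoic acid: the iodonium forms on the C6=C7 bond on the face away from the carboxylate, which closes 5-endo onto C6, so the axis is converted to the C6 centre of the target (net inversion relative to the propargylic alcohol) and iodine is left on C7.

Step 11
Reactants: 14 C7-iodo butenolide
Product: 15 (2S)-2-[(2R,3R)-3-(but-3-en-1-yl)-3-methyloxiran-2-yl]-4-({[tert-butyl(dimethyl)silyl]oxy}methyl)-5-oxo-2,5-dihydrofuran-3-carbaldehyde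
Conditions: Pd(PPh3)4 (5 mol%), CO (3 atm), Bu3SnH (syringe pump), THF, 50 °C
Reagents that add atoms: carbon monoxide, [C-]#[O+]
Why: Palladium-catalysed formylation of a vinyl iodide with CO and a tin hydride (reductive carbonylation): slow addition of the hydride under CO pressure lets CO insertion outrun direct reduction of the C7–palladium bond, and the neutral medium spares the acidic C6–H and the oxirane.

Step 12
Reactants: 16 3-chloro-2-methylpropene
Product: 18 tributyl(2-methylprop-2-en-1-yl)stannane, via (2-methylallyl)magnesium chloride 17 (not isolated)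
Conditions: Mg, THF, 0 °C → rt; then Bu3SnCl, 0 °C → rt; distillation
Reagents that add atoms: tributyltin chloride, CCCC[Sn](Cl)(CCCC)CCCC
Why: Grignard formation from the allylic chloride and transmetallation to tin is the standard preparation of allylic stannanes.

Step 13
Reactants: 15 C7-formyl butenolide; 18 tributyl(2-methylprop-2-en-1-yl)stannane
Product: 19 (5S)-5-[(2R,3R)-3-(but-3-en-1-yl)-3-methyloxiran-2-yl]-3-({[tert-butyl(dimethyl)silyl]oxy}methyl)-4-[(1S)-1-hydroxy-3-methylbut-3-en-1-yl]furan-2(5H)-one
Conditions: (S)-BINOL (20 mol%), Ti(OiPr)4 (10 mol%), 4 Å MS, CH2Cl2, −20 °C; aq. NaHCO3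
Reagents that add atoms: none
Why: Keck asymmetric methallylation: the (S)-BINOL–titanium Lewis acid should direct the stannane to the Si face of the aldehyde and so give the 8S carbinol under catalyst control, with 1,2-addition assured because the β-carbon of the enal (C11) is fully substituted.

Step 14
Reactants: 19 C8 alcohol
Product: 20 (5S)-5-[(2R,3R)-3-(but-3-en-1-yl)-3-methyloxiran-2-yl]-3-({[tert-butyl(dimethyl)silyl]oxy}methyl)-4-[(1S)-3-methyl-1-(triethylsilyloxy)but-3-en-1-yl]furan-2(5H)-one
Conditions: Et3SiCl, imidazole, DMF, 0 °C → rt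
Reagents that add atoms: chlorotriethylsilane, CC[Si](Cl)(CC)CC
Why: Silylation of the secondary alcohol with imidazole as base, which is too weak to deprotonate C6–H and trigger β-elimination of the oxirane.

Step 15
Reactants: 20 epoxy butenolide diene
Product: 21 (1(10)Z,4R,5R,6S,8S)-13-[tert-butyl(dimethyl)silyl]oxy-4,5-epoxy-8-(triethylsilyloxy)germacra-1(10),7(11)-dien-12,6-olide
Conditions: second-generation Grubbs catalyst RuCl2(=CHPh)(PCy3)(H2IMes) (10 mol% in two portions), toluene (1 mM), 80 °C, argon sparge
Reagents that add atoms: none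
Why: Olefin metathesis by the Chauvin mechanism: the ruthenium benzylidene exchanges onto the monosubstituted C1 vinyl group, the new alkylidene adds to the 1,1-disubstituted C10 alkene through a ruthenacyclobutane, and cycloreversion releases the trisubstituted C1=C10 alkene and ethene, whose loss drives the reaction. The closest known reaction type is ring-closing metathesis to trisubstituted medium-ring cycloalkenes with second-generation ruthenium carbenes. The ten-membered carbocycle C1–C10 is closed by joining its two chain termini (C1 and C10) intramolecularly, and the oxirane and butenolide already in place remove rotors between C4 and C8 and turn the two alkenes toward each other. No stereocentre is formed. The step needs the Z geometry and cyclisation in preference to oligomerisation: the Z isomer is expected to be the less strained one in a ten-membered ring that also holds a trans-oxirane and the sp2 carbon C7, the N-heterocyclic carbene catalyst allows equilibration toward it, and high dilution with removal of ethene suppresses intermolecular metathesis. Neither reacting alkene is allylic to oxygen, and the tetrasubstituted electron-poor butenolide alkene and the oxirane should not engage the carbene.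

Step 16
Reactants: 21 1(10)Z-ene
Product: 23 (1S,4R,5R,6S,8S,10S)-13-[tert-butyl(dimethyl)silyl]oxy-4,5-epoxy-1-hydroxy-8-(triethylsilyloxy)germacr-7(11)-en-12,6-olide, via C1 alkylborane 22 (not isolated)
Conditions: BH3·SMe2, THF, 0 °C; then aq. NaOAc, 30% H2O2, 0 °C → rt
Reagents that add atoms: hydrogen peroxide, OO
Why: Hydroboration–oxidation: borane adds syn and anti-Markovnikov (boron to C1, hydrogen to C10) to the only electron-rich alkene, and attack on the α face of the Z alkene (the face of the C8 oxygen, expected to be the open face of the conformer held by the trans-oxirane and the butenolide) sets 1S and 10S together, after which acetate-buffered peroxide replaces boron by hydroxyl with retention without harming the lactone.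

Step 17
Reactants: 23 C1 alcohol
Product: 24 (1S,4R,5R,6S,8S,10S)-1-acetoxy-13-[tert-butyl(dimethyl)silyl]oxy-4,5-epoxy-8-(triethylsilyloxy)germacr-7(11)-en-12,6-olide
Conditions: Ac2O, pyridine, DMAP (cat.), CH2Cl2, 0 °C → rt
Reagents that add atoms: acetic anhydride, CC(=O)OC(C)=O
Why: DMAP-catalysed acetylation of the only free hydroxyl under weakly basic conditions.

Step 18
Reactants: 24 C1 acetate
Product: 25 (1S,4R,5R,6S,8S,10S)-1-acetoxy-13-[tert-butyl(dimethyl)silyl]oxy-4,5-epoxy-8-hydroxygermacr-7(11)-en-12,6-olide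
Conditions: HF·pyridine, pyridine, THF, 0 °C
Reagents that add atoms: none
Why: Selective desilylation: buffered HF·pyridine at 0 °C should cleave the secondary triethylsilyl ether well before the primary tert-butyldimethylsilyl ether, and the medium is too weakly acidic to open the oxirane.

Step 19
Reactants: 25 C8 alcohol
Product: 26 (1S,4R,5R,6S,8S,10S)-1-acetoxy-13-[tert-butyl(dimethyl)silyl]oxy-4,5-epoxy-8-(2-methylprop-2-enoyloxy)germacr-7(11)-en-12,6-olide
Conditions: methacrylic anhydride, DMAP, pyridine, CH2Cl2, 0 °C → rt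
Reagents that add atoms: methacrylic anhydride, C=C(C)C(=O)OC(=O)C(C)=C
Why: DMAP-catalysed acylation of the hindered C8 alcohol with the anhydride under conditions too weakly basic to deprotonate C6–H or polymerise the methacrylate.

Step 20
Reactants: 26 C13 silyl ether
Product: 27 glaucolide L, (1S,4R,5R,6S,8S,10S)-1-acetoxy-4,5-epoxy-13-hydroxy-8-(2-methylprop-2-enoyloxy)germacr-7(11)-en-12,6-olide
Conditions: HF·pyridine, THF, 0 °C → rt
Reagents that add atoms: none
Why: Fluoride cleavage of the primary silyl ether in a slightly acidic medium, which avoids acyl migration to the freed C13 hydroxyl and base-induced elimination at C6 and leaves the oxirane and both esters intact.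

**Compound list**

1 | ethyl but-2-ynoate | CC#CC(=O)OCC | starting material
2 | but-3-enylmagnesium bromide | C=CCC[Mg]Br | starting material
3 | ethyl (2E)-3-methylhepta-2,6-dienoate | CCOC(=O)/C=C(\C)CCC=C | intermediate
4 | (2E)-3-methylhepta-2,6-dien-1-ol | OC/C=C(\C)CCC=C | intermediate
5 | [(2R,3R)-3-(but-3-en-1-yl)-3-methyloxiran-2-yl]methanol | OC[C@H]1O[C@]1(C)CCC=C | intermediate
6 | (2S,3R)-3-(but-3-en-1-yl)-3-methyloxirane-2-carbaldehyde | O=C[C@H]1O[C@]1(C)CCC=C | intermediate
7 | tert-butyldimethyl(prop-2-yn-1-yloxy)silane | C#CCO[Si](C)(C)C(C)(C)C | starting material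
8 | lithium acetylide of 7 | [Li]C#CCO[Si](C)(C)C(C)(C)C | intermediate (not isolated)
9 | 1-[(2R,3R)-3-(but-3-en-1-yl)-3-methyloxiran-2-yl]-4-[tert-butyl(dimethyl)silyl]oxybut-2-yn-1-ol, both carbinol (C6) epimers | OC(C#CCO[Si](C)(C)C(C)(C)C)[C@H]1O[C@]1(C)CCC=C | intermediate
10 | 1-[(2S,3R)-3-(but-3-en-1-yl)-3-methyloxiran-2-yl]-4-[tert-butyl(dimethyl)silyl]oxybut-2-yn-1-one | O=C(C#CCO[Si](C)(C)C(C)(C)C)[C@H]1O[C@]1(C)CCC=C | intermediate
11 | (1R)-1-[(2R,3R)-3-(but-3-en-1-yl)-3-methyloxiran-2-yl]-4-[tert-butyl(dimethyl)silyl]oxybut-2-yn-1-ol | O[C@H](C#CCO[Si](C)(C)C(C)(C)C)[C@H]1O[C@]1(C)CCC=C | intermediate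
12 | methanesulfonate of 11 | CS(=O)(=O)O[C@H](C#CCO[Si](C)(C)C(C)(C)C)[C@H]1O[C@]1(C)CCC=C | intermediate
13 | (aR)-4-[(2R,3R)-3-(but-3-en-1-yl)-3-methyloxiran-2-yl]-2-({[tert-butyl(dimethyl)silyl]oxy}methyl)buta-2,3-dienoic acid | OC(=O)C(CO[Si](C)(C)C(C)(C)C)=[C@]=C([H])[C@H]1O[C@]1(C)CCC=C | intermediate
14 | (5R)-5-[(2R,3R)-3-(but-3-en-1-yl)-3-methyloxiran-2-yl]-3-({[tert-butyl(dimethyl)silyl]oxy}methyl)-4-iodofuran-2(5H)-one | IC1=C(CO[Si](C)(C)C(C)(C)C)C(=O)O[C@@H]1[C@H]1O[C@]1(C)CCC=C | intermediate
15 | (2S)-2-[(2R,3R)-3-(but-3-en-1-yl)-3-methyloxiran-2-yl]-4-({[tert-butyl(dimethyl)silyl]oxy}methyl)-5-oxo-2,5-dihydrofuran-3-carbaldehyde | O=CC1=C(CO[Si](C)(C)C(C)(C)C)C(=O)O[C@@H]1[C@H]1O[C@]1(C)CCC=C | intermediate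
16 | 3-chloro-2-methylpropene | C=C(C)CCl | starting material
17 | (2-methylallyl)magnesium chloride | C=C(C)C[Mg]Cl | intermediate (not isolated)
18 | tributyl(2-methylprop-2-en-1-yl)stannane | C=C(C)C[Sn](CCCC)(CCCC)CCCC | intermediate
19 | (5S)-5-[(2R,3R)-3-(but-3-en-1-yl)-3-methyloxiran-2-yl]-3-({[tert-butyl(dimethyl)silyl]oxy}methyl)-4-[(1S)-1-hydroxy-3-methylbut-3-en-1-yl]furan-2(5H)-one | O[C@@H](CC(C)=C)C1=C(CO[Si](C)(C)C(C)(C)C)C(=O)O[C@@H]1[C@H]1O[C@]1(C)CCC=C | intermediate
20 | triethylsilyl ether of 19 (metathesis precursor) | CC[Si](CC)(CC)O[C@@H](CC(C)=C)C1=C(CO[Si](C)(C)C(C)(C)C)C(=O)O[C@@H]1[C@H]1O[C@]1(C)CCC=C | intermediate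
21 | (1(10)Z,4R,5R,6S,8S)-13-[tert-butyl(dimethyl)silyl]oxy-4,5-epoxy-8-(triethylsilyloxy)germacra-1(10),7(11)-dien-12,6-olide | CC[Si](CC)(CC)O[C@H]1C/C(C)=C\CC[C@@]2(C)O[C@@H]2[C@H]2OC(=O)C(CO[Si](C)(C)C(C)(C)C)=C12 | intermediate
22 | C1 alkylborane (BH2 on C1, H on C10, both α) | CC[Si](CC)(CC)O[C@H]1C[C@H](C)[C@@H](B)CC[C@@]2(C)O[C@@H]2[C@H]2OC(=O)C(CO[Si](C)(C)C(C)(C)C)=C12 | intermediate (not isolated)
23 | (1S,4R,5R,6S,8S,10S)-13-[tert-butyl(dimethyl)silyl]oxy-4,5-epoxy-1-hydroxy-8-(triethylsilyloxy)germacr-7(11)-en-12,6-olide | CC[Si](CC)(CC)O[C@H]1C[C@H](C)[C@@H](O)CC[C@@]2(C)O[C@@H]2[C@H]2OC(=O)C(CO[Si](C)(C)C(C)(C)C)=C12 | intermediate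
24 | 1-acetate of 23 | CC[Si](CC)(CC)O[C@H]1C[C@H](C)[C@@H](OC(C)=O)CC[C@@]2(C)O[C@@H]2[C@H]2OC(=O)C(CO[Si](C)(C)C(C)(C)C)=C12 | intermediate
25 | (1S,4R,5R,6S,8S,10S)-1-acetoxy-13-[tert-butyl(dimethyl)silyl]oxy-4,5-epoxy-8-hydroxygermacr-7(11)-en-12,6-olide | O[C@H]1C[C@H](C)[C@@H](OC(C)=O)CC[C@@]2(C)O[C@@H]2[C@H]2OC(=O)C(CO[Si](C)(C)C(C)(C)C)=C12 | intermediate
26 | 8-methacrylate of 25 | C=C(C)C(=O)O[C@H]1C[C@H](C)[C@@H](OC(C)=O)CC[C@@]2(C)O[C@@H]2[C@H]2OC(=O)C(CO[Si](C)(C)C(C)(C)C)=C12 | intermediate
27 | glaucolide L | C=C(C)C(=O)O[C@H]1C[C@H](C)[C@@H](OC(C)=O)CC[C@@]2(C)O[C@@H]2[C@H]2OC(=O)C(CO)=C12 | target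

**Step count**

Total steps: 20. Longest linear sequence: 19 (steps 1–11 and 13–20; step 12 is a one-step side branch).

**Steps most likely to fail**

Step 15 (ring-closing metathesis). The process at risk is closure to the E-configured C1=C10 alkene, or to an E/Z mixture, if the Z preference assumed for this ring does not hold. Slow closure with oligomerisation is the second concern. The fallback sets out from 20 and uses the E isomer instead of discarding it. The same metathesis gives the (1(10)E)-alkene F1. Hydroboration–oxidation as in step 16 adds H and OH syn, which from F1 should lead to the C1 epimer, the 1R,10S alcohol F2, as long as hydrogen is again delivered to the α face of C10. Mitsunobu esterification of F2 with acetic acid (PPh3, diisopropyl azodicarboxylate, toluene, 0 °C) inverts C1 and gives acetate 24, where the route is rejoined.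

Step 16 (hydroboration). The process at risk is poor or reversed facial selectivity: borane adding to the β face would give the 1R,10R alcohol, because the selectivity rests only on the ring conformation. Reduction of the lactone by excess borane is a lesser concern. The fallback sets out from 21 and replaces substrate control by reagent control. Monoisopinocampheylborane is used in THF at −25 °C; the antipode matched to the α face is chosen after a trial with both, each being made from one enantiomer of α-pinene. Acetaldehyde then expels α-pinene and leaves the diethyl C1-boronate F3. Oxidation of F3 (aq. NaOAc, H2O2) gives 23, where the route is rejoined.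

Step 9 (hydrocarboxylation). The process at risk is solvolysis of the mesylate and acid-promoted opening of the trisubstituted oxirane, since water and a strong acid are both present before carbonylation is complete. The fallback sets out from 11 and changes the mode of ionisation. The alcohol is converted to its methyl carbonate F4 (ClCO2Me, pyridine, CH2Cl2, 0 °C). Decarboxylative carbonylation under neutral, anhydrous conditions (Pd2(dba)3·CHCl3, PPh3, CO 5 atm, MeOH, THF, 40 °C) follows the same anti SN2′ course and gives the methyl allenoate F5, so that neither water nor a sulfonic acid is present. Iodolactonisation of the ester (I2, NaHCO3, MeCN–H2O, 0 °C) gives 14, where the route is rejoined.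

**Further compounds**

F1 | step 15 | (1(10)E,4R,5R,6S,8S)-13-[tert-butyl(dimethyl)silyl]oxy-4,5-epoxy-8-(triethylsilyloxy)germacra-1(10),7(11)-dien-12,6-olide | CC[Si](CC)(CC)O[C@H]1C/C(C)=C/CC[C@@]2(C)O[C@@H]2[C@H]2OC(=O)C(CO[Si](C)(C)C(C)(C)C)=C12
F2 | step 15 | (1R,4R,5R,6S,8S,10S)-13-[tert-butyl(dimethyl)silyl]oxy-4,5-epoxy-1-hydroxy-8-(triethylsilyloxy)germacr-7(11)-en-12,6-olide | CC[Si](CC)(CC)O[C@H]1C[C@H](C)[C@H](O)CC[C@@]2(C)O[C@@H]2[C@H]2OC(=O)C(CO[Si](C)(C)C(C)(C)C)=C12
F3 | step 16 | diethyl C1-boronate corresponding to 23 | CC[Si](CC)(CC)O[C@H]1C[C@H](C)[C@@H](B(OCC)OCC)CC[C@@]2(C)O[C@@H]2[C@H]2OC(=O)C(CO[Si](C)(C)C(C)(C)C)=C12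
F4 | step 9 | methyl carbonate of 11 | COC(=O)O[C@H](C#CCO[Si](C)(C)C(C)(C)C)[C@H]1O[C@]1(C)CCC=C
F5 | step 9 | methyl ester of 13 (methyl allenoate) | COC(=O)C(CO[Si](C)(C)C(C)(C)C)=[C@]=C([H])[C@H]1O[C@]1(C)CCC=C
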